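Late in flask eta, what matters is no longer how bis adduct is made but how long it has stood beside leftover partner.

all flasks: time 80 min
- gamma: substrate 0.21 M; partner 0.252 M (fed, over 1.0 h); all else is in the flask from the start; the feed brings no volume worth counting
- theta: substrate 0.21 M (fed, over 15 min); partner 0.252 M; all else is in the flask from the start; the feed brings no volume worth counting
- epsilon: substrate 0.21 M; partner 0.252 M (in portions, 3, over 1.0 h); first portion at the start, last at 1.0 h
- eta: substrate 0.21 M; partner 0.252 M; everything together at the start
- alpha: substrate 0.21 M (fed, over 1.0 h); partner 0.252 M; all else is in the flask from the start; the feed brings no volume worth counting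

* the best flask by share of bis adduct in bis adduct plus tris adduct; "all alike" if 1.5 percentage points covers them all (gamma / theta / epsilon / eta / alpha / all alike)
* share of bis adduct in bis adduct plus tris adduct at the end, gamma
* share of bis adduct in bis adduct plus tris adduct at the end, theta
* share of bis adduct in bis adduct plus tris adduct at the end, epsilon
* share of bis adduct in bis adduct plus tris adduct at the end, eta
* share of bis adduct in bis adduct plus tris adduct at the end, alpha

    substrate + partner → first product (k1 = 2.41 M⁻¹ min⁻¹)
    partner + first product → bis adduct (k2 = 0.137 M⁻¹ min⁻¹)
    partner + bis adduct → tris adduct (k3 = 0.0783 M⁻¹ min⁻¹)
    first product → decomposed reagent (k4 = 0.177 min⁻¹)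
    first product → side product (k5 = 0.534 min⁻¹)
    bis adduct → over-reaction product (k6 = 0.0172 min⁻¹)

I compare eta with theta, which looks nearly the same: the charges are equal, but theta takes its substrate over 15 min instead of at once. In both flasks substrate is the limiting reagent, and the excess of partner is 0.0420 M. Partner also feeds bis adduct, but first product is lost at 0.711 min⁻¹ and meets partner at 0.0345 min⁻¹ at most. So 4.63% of it goes on, which costs at most 0.00972 M of partner.

I therefore freeze c(partner) at the excess. Bis adduct then decays pseudo-first-order, and I call its late loss constant λ: the constant of its conversion to over-reaction product plus the constant of its conversion to tris adduct times the frozen c(partner), 0.0205 min⁻¹. Of what it loses, the fraction 16.1% becomes tris adduct. The ratio of tris adduct to bis adduct after a time t is that fraction times one less than e^(λt).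

I run this clock over the whole 80 min, which overcounts the age of bis adduct but undercounts the richer partner of the first minutes, so the two errors pull opposite ways. Theta's feed is shorter than the lifetime of bis adduct, so I expect it to end close to eta. I give eta 60.0% and theta 60.0%. I commit to no number for gamma, epsilon and alpha, whose dosing lasts 1.0 h and gives the clock no single start.

The forecast names gamma as best, with gamma 91%, theta 56%, epsilon 89%, eta 50% and alpha 54%, holding of gamma and epsilon that “little bis adduct sees free partner and it forms late”. My eta figure stands above its own.

The simulation ranks epsilon first with 89.4%, ahead of the forecast's choice, gamma, at 87.1%; theta gives 58.1%, eta 59.3% and alpha 56.8%. Eta has not come to rest at 80 min: bis adduct stands at 0.433% of the substrate charged and tris adduct at 0.297%. At 800 min eta's bis adduct reads 0%, and the fraction taken from λ puts tris adduct at 0.367%, against a simulated 0.360%. In epsilon the same fraction gives 0.0870% against a simulated 0.0882%, and epsilon's share falls to 0%.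

All constants were drawn at random within sensible limits; the flask was simulated.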